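The rate coefficient of the gamma run, rate over [substrate]·[partner], read 0.0464 M⁻¹ min⁻¹ between 31 min and 42 min, against 0.0135 M⁻¹ min⁻¹ over the first 7.2 min, and I started from that rise.

| setting | gamma | alpha | beta | epsilon | eta |
|---|---|---|---|---|---|
| substrate | 0.500 M | 0.200 M | 0.500 M | 0.500 M | 0.100 M |
| partner | 0.550 M | 0.250 M | 0.550 M | 1.10 M | 0.110 M |
| catalyst | 0.00100 M | 0.00100 M | 0.00300 M | 0.00100 M | 0.00100 M |
| time |  |  |  |  | 42 min |

- gamma run (time / min: [target] / M): 2.4: 0.0067; 7.2: 0.0254; 14: 0.0604; 22: 0.1010; 31: 0.1557; 42: 0.2144
- alpha run (time / min: [target] / M): 2.4: 0.0037; 7.2: 0.0064; 14: 0.0117; 22: 0.0139; 31: 0.0202; 42: 0.0227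
- beta run (time / min: [target] / M): 2.4: 0.0247; 7.2: 0.0705; 14: 0.1389; 22: 0.2059; 31: 0.2622; 42: 0.3054
- epsilon run (time / min: [target] / M): 2.4: 0.0167; 7.2: 0.0639; 14: 0.1613; 22: 0.2692; 31: 0.3614; 42: 0.4095

(standard deviation of a reading: 0.002 M)

- Overall: substrate + partner -> target, with catalyst as catalyst.
- Constant volume, constant temperature.
- A reading of a species includes what of it is bound.
- An order is taken over about fifteen percent of the charge, up and down.

- apparent order in [catalyst] of the starting rate, round the charge of the gamma run (the rate where two percent of its substrate have turned into target)
- apparent order in [partner] of the starting rate, round the charge of the gamma run (the rate where two percent of its substrate have turned into target)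
- target in the eta run at 42 min, as a share of the substrate charged

The coefficient climbed while substrate and partner fell, so I read the gamma run as autocatalysis: target itself adds to the rate. The two windows stood at mean target shares of 2.54% and 37.0% of the substrate charged. I took the gain as linear in that share and independent of catalyst, which gave a slope of 0.0956 M⁻¹ min⁻¹ per whole charge and a coefficient of 0.0110 M⁻¹ min⁻¹ at no target.

But the orders are asked at a share of two percent, and the promoted term is already present there. Its part of the coefficient came to 14.8%, and this promoted share, the part of the rate at a given target share that does not scale with catalyst, lowers the catalyst order from one. So I reckoned that order, the bare coefficient over the whole coefficient at that share, at 0.852. Partner stands in both terms, so I took its order as 1. For the eta run, the bare coefficient with the charged partner gave me a share of 5.10%.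

The forecast gave 0.97, 1.05 and 4.7%. It too held that “target promotes the reaction”, but its catalyst order stood higher than mine.

The flask gave 0.84, 1.0 and 5.42%.

    catalyst + substrate ⇌ catalyst-substrate complex, settled at all times (0.3150 M⁻¹)
    catalyst-substrate complex + partner → target + catalyst + by-product (41.76 M⁻¹ min⁻¹)
    target → decomposed product (0.003684 min⁻¹)
    substrate + partner + target → 2 target (0.2328 M⁻² min⁻¹)

With the step substrate + partner + target → 2 target taken away, the catalyst order of the gamma run goes from 0.84 to 1.0, so the promoted share of 14.8% is what that order gives up. The eta run ended at a target equal to 1.08% of the gamma charge, where the same share reads 8.57%. Taking 0.5 of that as its mean over the run, the step adds 0.23 percentage points. The eta run without the step gives 5.16% against 5.42%.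

The readings stem from a simulated flask for an exercise; noise was put on by code.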